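**Retrosynthetic overview**
- The C6–OOH bond comes from SN2 perhydrolysis (inversion) of a (6R)-mesylate. The (6R)-carbinol comes from CBS reduction of the isopropenyl ketone, which is built from a C6 aldehyde (carried as a dioxolane) and 2-bromopropene.
- The C1–O–aryl ether comes from a Mitsunobu coupling of the C1 allylic alcohol with 4-hydroxy-5-methylcoumarin. Its pyranone ring, the only ring closed in the route, is made first from 2-hydroxy-6-methylbenzoic acid.
- The plan rests on the acyclic trisubstituted C2=C3 alkene: the C1H2O arm and the C10H2O arm are cis, and the C4 chain is trans to C1. C3–C4 and C1–C2 are both cut in one operation, back to propargyl alcohol, an acetal-bearing Grignard reagent and formaldehyde.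
- The two allylic hydroxyls of the resulting diol are distinguished by hindrance: C1–OH lies next to the C2–H methine, C10–OH next to the fully substituted C3.

Key step: step 2

Remark: the target is read as the (2Z,6S) isomer. The chain is numbered C1 (ether CH2) to C8 (terminal =CH2), with C10 the hydroxymethyl carbon on C3; formaldehyde is supplied as the monomer by cracking paraformaldehyde.

**Step 1**
Reactants: 1 2-(2-bromoethyl)-1,3-dioxolane
Product: 2 2-(1,3-dioxolan-2-yl)ethylmagnesium bromide
Conditions: Mg turnings, cat. I2, THF, 25–30 °C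
Reagents that add atoms: magnesium, [Mg]
Why: Grignard formation by insertion of magnesium into the primary C–Br bond; the dioxolane is inert as long as the solution stays at or below about 30 °C, above which this beta-acetal Grignard reagent fragments.

**Step 2**
Reactants: 2 2-(1,3-dioxolan-2-yl)ethylmagnesium bromide; 3 propargyl alcohol; 4 formaldehyde
Product: 6 (Z)-2-[2-(1,3-dioxolan-2-yl)ethyl]but-2-ene-1,4-diol, via oxamagnesacycle 5 (not isolated)
Conditions: 2 (2.6 equiv), CuI (10 mol %, monovalent copper), THF, −10 → 20 °C, 16 h; then CH2O gas (excess, from cracked paraformaldehyde), 0 °C → rt; aq. NH4Cl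
Reagents that add atoms: none
Why: Reagent 2 first deprotonates 3, and the alkylcopper species formed from catalytic CuI then adds across the alkyne of the magnesium alkoxide, placing the alkyl group on the internal carbon (C3) and the metal on the terminal carbon (C2); copper-to-magnesium exchange gives the five-membered oxamagnesacycle 5, in which magnesium on C2 is cis to the C10 alkoxymethyl arm and trans to the new C3–C4 bond (net anti addition). Formaldehyde then inserts into the C2–Mg bond with retention of alkene geometry, so C1 ends cis to C10 and trans to C4. The closest known reaction type is the CuI-catalysed anti-carbomagnesiation of propargylic alcohols with trapping of the chelated alkenylmagnesium by iodine, carbon dioxide or aldehydes. The only ring closed is the transient oxamagnesacycle (closure by O–Mg–C chelation), which is opened on aqueous work-up, so no ring remains and no stereocentre is formed. The step needs regioselectivity (alkyl to C3) and anti geometry, both secured by the magnesium alkoxide of 3, and the temperature is kept at or below 25 °C because 2 is thermally labile.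

**Step 3**
Reactants: 6 (Z)-2-[2-(1,3-dioxolan-2-yl)ethyl]but-2-ene-1,4-diol
Product: 7 (Z)-3-[2-(1,3-dioxolan-2-yl)ethyl]-4-hydroxybut-2-en-1-yl 2,2-dimethylpropanoate (pivalate on the C1 oxygen)
Conditions: t-BuCOCl (1.05 equiv), pyridine, CH2Cl2, −30 → 0 °C
Reagents that add atoms: pivaloyl chloride, CC(C)(C)C(=O)Cl
Why: Sterically controlled mono-acylation: the C1 hydroxyl sits on a CH2 next to the C2–H methine, whereas the C10 hydroxyl sits on a CH2 attached to the fully substituted C3 beside the C4 chain, so the bulky acyl chloride should esterify C1–OH preferentially at low temperature, and the minor regioisomer and any diester are removed by chromatography.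

**Step 4**
Reactants: 7 (Z)-3-[2-(1,3-dioxolan-2-yl)ethyl]-4-hydroxybut-2-en-1-yl 2,2-dimethylpropanoate
Product: 8 (Z)-4-[(tert-butyldiphenylsilyl)oxy]-3-[2-(1,3-dioxolan-2-yl)ethyl]but-2-en-1-yl 2,2-dimethylpropanoate
Conditions: TBDPSCl, imidazole, DMF, 0 °C → rt
Reagents that add atoms: tert-butyl(chloro)diphenylsilane, CC(C)(C)[Si](Cl)(c1ccccc1)c1ccccc1
Why: Imidazole-promoted silylation of the remaining primary allylic alcohol (Corey protocol) under conditions that should neither move the pivalate nor touch the acetal.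

**Step 5**
Reactants: 8 (Z)-4-[(tert-butyldiphenylsilyl)oxy]-3-[2-(1,3-dioxolan-2-yl)ethyl]but-2-en-1-yl 2,2-dimethylpropanoate
Product: 9 (Z)-4-[(tert-butyldiphenylsilyl)oxy]-3-[2-(1,3-dioxolan-2-yl)ethyl]but-2-en-1-ol
Conditions: i-Bu2AlH (2.5 equiv), CH2Cl2, −78 °C; aq. potassium sodium tartrate
Reagents that add atoms: none
Why: Reductive cleavage of the ester by i-Bu2AlH at −78 °C frees the C1 alcohol while the silyl ether and the dioxolane, both inert to the hydride at this temperature, stay on, which completes the exchange of protecting groups between C1 and C10.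

**Step 6**
Reactants: 10 2-hydroxy-6-methylbenzoic acid
Product: 11 1-(2-hydroxy-6-methylphenyl)ethan-1-one
Conditions: MeLi (3.5 equiv), THF, 0 °C → rt; poured into cold aq. HCl
Reagents that add atoms: methyllithium, [Li]C
Why: Ketone synthesis by addition of an organolithium to a lithium carboxylate: two equivalents of MeLi deprotonate acid and phenol, the third adds to the carboxylate, and the geminal dialkoxide, shielded by two ortho substituents, resists a second addition until it collapses to the methyl ketone on acidic work-up.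

**Step 7**
Reactants: 11 1-(2-hydroxy-6-methylphenyl)ethan-1-one
Product: 12 4-hydroxy-5-methyl-2H-chromen-2-one (4-hydroxy-5-methylcoumarin)
Conditions: NaH (4 equiv), (EtO)2CO, toluene, 100 °C; aq. HCl
Reagents that add atoms: diethyl carbonate, CCOC(=O)OCC
Why: Standard 4-hydroxycoumarin synthesis from an ortho-hydroxyacetophenone: the ketone enolate is C-acylated by diethyl carbonate (Claisen-type condensation) and the phenoxide closes the pyranone ring by lactonization onto the beta-keto ester, with the methyl group fixed at C5 because it is already ortho to the acyl carbon in 10.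

**Step 8**
Reactants: 9 (Z)-4-[(tert-butyldiphenylsilyl)oxy]-3-[2-(1,3-dioxolan-2-yl)ethyl]but-2-en-1-ol; 12 4-hydroxy-5-methyl-2H-chromen-2-one
Product: 13 4-{[(Z)-4-[(tert-butyldiphenylsilyl)oxy]-3-[2-(1,3-dioxolan-2-yl)ethyl]but-2-en-1-yl]oxy}-5-methyl-2H-chromen-2-one
Conditions: PPh3, DIAD, THF, 0 °C → rt
Reagents that add atoms: none
Why: Mitsunobu etherification: the acidic enol of 12 (pKa about 4) is alkylated on the C4 oxygen by SN2 displacement of the oxyphosphonium at the primary allylic C1, which leaves the C2=C3 geometry untouched and is not expected to proceed with allylic transposition because C3 is fully substituted; any 2-alkoxychromone isomer is separated.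

**Step 9**
Reactants: 13 4-{[(Z)-4-[(tert-butyldiphenylsilyl)oxy]-3-[2-(1,3-dioxolan-2-yl)ethyl]but-2-en-1-yl]oxy}-5-methyl-2H-chromen-2-one
Product: 14 (Z)-4-{[(tert-butyldiphenylsilyl)oxy]methyl}-6-[(5-methyl-2-oxo-2H-chromen-4-yl)oxy]hex-4-enal
Conditions: pyridinium p-toluenesulfonate (cat.), acetone/H2O (10:1), 55 °C
Reagents that add atoms: water, O
Why: Acid-catalysed hydrolysis (transacetalization to acetone) of the aldehyde dioxolane under conditions mild enough for the primary TBDPS ether, the allylic coumarinyl ether and the lactone.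

**Step 10**
Reactants: 14 (Z)-4-{[(tert-butyldiphenylsilyl)oxy]methyl}-6-[(5-methyl-2-oxo-2H-chromen-4-yl)oxy]hex-4-enal; 15 2-bromopropene
Product: 16 4-{[(2Z)-3-{[(tert-butyldiphenylsilyl)oxy]methyl}-6-hydroxy-7-methylocta-2,7-dien-1-yl]oxy}-5-methyl-2H-chromen-2-one (racemic at C6)
Conditions: CrCl2 (4 equiv, divalent chromium), NiCl2 (1 mol %, divalent nickel), DMF, rt
Reagents that add atoms: none
Why: Nozaki–Hiyama–Kishi reaction: the alkenylchromium species formed from 15 under nickel catalysis adds only to the aldehyde and ignores the lactone, the enol ether and the silyl ether, giving the isopropenyl carbinol as a racemate that is corrected in the next two steps.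

**Step 11**
Reactants: 16 4-{[(2Z)-3-{[(tert-butyldiphenylsilyl)oxy]methyl}-6-hydroxy-7-methylocta-2,7-dien-1-yl]oxy}-5-methyl-2H-chromen-2-one
Product: 17 4-{[(2Z)-3-{[(tert-butyldiphenylsilyl)oxy]methyl}-7-methyl-6-oxoocta-2,7-dien-1-yl]oxy}-5-methyl-2H-chromen-2-one
Conditions: Dess–Martin periodinane, NaHCO3, CH2Cl2, 0 °C → rt
Reagents that add atoms: none
Why: Dess–Martin oxidation of the secondary allylic alcohol under buffered conditions gives the alpha-methyl enone without touching the alkenes or the allylic ether; the enone is used promptly.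

**Step 12**
Reactants: 17 4-{[(2Z)-3-{[(tert-butyldiphenylsilyl)oxy]methyl}-7-methyl-6-oxoocta-2,7-dien-1-yl]oxy}-5-methyl-2H-chromen-2-one
Product: 18 4-{[(2Z,6R)-3-{[(tert-butyldiphenylsilyl)oxy]methyl}-6-hydroxy-7-methylocta-2,7-dien-1-yl]oxy}-5-methyl-2H-chromen-2-one
Conditions: (S)-1-methyl-3,3-diphenyltetrahydro-1H,3H-pyrrolo[1,2-c][1,3,2]oxazaborole ((S)-Me-CBS, 0.5 equiv), catecholborane (2 equiv), CH2Cl2, −78 °C
Reagents that add atoms: none
Why: Corey–Bakshi–Shibata reduction: with the (S)-oxazaborolidine the ketone binds boron anti to the larger, alpha-branched isopropenyl group and hydride from catecholborane goes to the face that gives the (6R) carbinol (the same sense as acetophenone to (R)-1-phenylethanol), while catecholborane at −78 °C should neither hydroborate the alkenes nor reduce the lactone.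

**Step 13**
Reactants: 18 4-{[(2Z,6R)-3-{[(tert-butyldiphenylsilyl)oxy]methyl}-6-hydroxy-7-methylocta-2,7-dien-1-yl]oxy}-5-methyl-2H-chromen-2-one
Product: 19 (2Z,6R)-3-{[(tert-butyldiphenylsilyl)oxy]methyl}-7-methyl-1-[(5-methyl-2-oxo-2H-chromen-4-yl)oxy]octa-2,7-dien-6-yl methanesulfonate
Conditions: Ms2O, Et3N, CH2Cl2, −30 °C; cold aqueous wash, used crude at once
Reagents that add atoms: methanesulfonic anhydride, CS(=O)(=O)OS(C)(=O)=O
Why: Sulfonylation on oxygen keeps the C6 configuration, and the anhydride is chosen over the chloride so that no chloride ion is present to displace the labile allylic mesylate and erode the configuration by double inversion.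

**Step 14**
Reactants: 19 (2Z,6R)-3-{[(tert-butyldiphenylsilyl)oxy]methyl}-7-methyl-1-[(5-methyl-2-oxo-2H-chromen-4-yl)oxy]octa-2,7-dien-6-yl methanesulfonate
Product: 20 4-{[(2Z,6S)-3-{[(tert-butyldiphenylsilyl)oxy]methyl}-6-hydroperoxy-7-methylocta-2,7-dien-1-yl]oxy}-5-methyl-2H-chromen-2-one
Conditions: 50% aq. H2O2 (large excess), KOH (1.2 equiv), THF/MeOH, −10 → 0 °C; NaH2PO4 buffer work-up
Reagents that add atoms: hydrogen peroxide, OO
Why: Perhydrolysis of a methanesulfonate, a reaction known for secondary alkyl and for allylic sulfonates: hydroperoxide anion, an alpha-effect nucleophile, displaces the secondary allylic mesylate by SN2 with inversion and so turns the (6R) sulfonate into the (6S) hydroperoxide, helped by the unsubstituted terminus of the 2-methylallyl unit (reluctant ionization) and by the small amount of KOH in a large excess of H2O2, which should spare the pyranone.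

**Step 15**
Reactants: 20 4-{[(2Z,6S)-3-{[(tert-butyldiphenylsilyl)oxy]methyl}-6-hydroperoxy-7-methylocta-2,7-dien-1-yl]oxy}-5-methyl-2H-chromen-2-one
Product: 21 4-{[(2Z,6S)-6-hydroperoxy-3-(hydroxymethyl)-7-methylocta-2,7-dien-1-yl]oxy}-5-methyl-2H-chromen-2-one
Conditions: HF·pyridine, pyridine, THF, 0 °C → rt
Reagents that add atoms: none
Why: Fluoride cleavage of the silyl ether under buffered acidic conditions, which should leave the hydroperoxide, the allylic ether and the lactone intact and avoids the base-induced dehydration of the secondary hydroperoxide to the enone (Kornblum–DeLaMare).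

**Compound list**
1 | 2-(2-bromoethyl)-1,3-dioxolane | BrCCC1OCCO1 | starting material
2 | 2-(1,3-dioxolan-2-yl)ethylmagnesium bromide | Br[Mg]CCC1OCCO1 | intermediate
3 | propargyl alcohol | C#CCO | starting material
4 | formaldehyde (from paraformaldehyde) | C=O | starting material
5 | 4-[2-(1,3-dioxolan-2-yl)ethyl]-2,5-dihydro-1,2-oxamagnesole (chelated alkenylmagnesium alkoxide, not isolated) | C1(CCC2OCCO2)=C[Mg]OC1 | intermediate
6 | (Z)-2-[2-(1,3-dioxolan-2-yl)ethyl]but-2-ene-1,4-diol | OC/C=C(/CCC1OCCO1)CO | intermediate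
7 | (Z)-3-[2-(1,3-dioxolan-2-yl)ethyl]-4-hydroxybut-2-en-1-yl 2,2-dimethylpropanoate | CC(C)(C)C(=O)OC/C=C(/CCC1OCCO1)CO | intermediate
8 | (Z)-4-[(tert-butyldiphenylsilyl)oxy]-3-[2-(1,3-dioxolan-2-yl)ethyl]but-2-en-1-yl 2,2-dimethylpropanoate | CC(C)(C)C(=O)OC/C=C(/CCC1OCCO1)CO[Si](c1ccccc1)(c1ccccc1)C(C)(C)C | intermediate
9 | (Z)-4-[(tert-butyldiphenylsilyl)oxy]-3-[2-(1,3-dioxolan-2-yl)ethyl]but-2-en-1-ol | OC/C=C(/CCC1OCCO1)CO[Si](c1ccccc1)(c1ccccc1)C(C)(C)C | intermediate
10 | 2-hydroxy-6-methylbenzoic acid | Cc1cccc(O)c1C(=O)O | starting material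
11 | 1-(2-hydroxy-6-methylphenyl)ethan-1-one | CC(=O)c1c(C)cccc1O | intermediate
12 | 4-hydroxy-5-methyl-2H-chromen-2-one | Cc1cccc2oc(=O)cc(O)c12 | intermediate
13 | 4-{[(Z)-4-[(tert-butyldiphenylsilyl)oxy]-3-[2-(1,3-dioxolan-2-yl)ethyl]but-2-en-1-yl]oxy}-5-methyl-2H-chromen-2-one | Cc1cccc2oc(=O)cc(OC/C=C(/CCC3OCCO3)CO[Si](c3ccccc3)(c3ccccc3)C(C)(C)C)c12 | intermediate
14 | (Z)-4-{[(tert-butyldiphenylsilyl)oxy]methyl}-6-[(5-methyl-2-oxo-2H-chromen-4-yl)oxy]hex-4-enal | Cc1cccc2oc(=O)cc(OC/C=C(/CCC=O)CO[Si](c3ccccc3)(c3ccccc3)C(C)(C)C)c12 | intermediate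
15 | 2-bromopropene | C=C(C)Br | starting material
16 | 4-{[(2Z)-3-{[(tert-butyldiphenylsilyl)oxy]methyl}-6-hydroxy-7-methylocta-2,7-dien-1-yl]oxy}-5-methyl-2H-chromen-2-one, racemic at C6 | Cc1cccc2oc(=O)cc(OC/C=C(/CCC(O)C(C)=C)CO[Si](c3ccccc3)(c3ccccc3)C(C)(C)C)c12 | intermediate
17 | 4-{[(2Z)-3-{[(tert-butyldiphenylsilyl)oxy]methyl}-7-methyl-6-oxoocta-2,7-dien-1-yl]oxy}-5-methyl-2H-chromen-2-one | Cc1cccc2oc(=O)cc(OC/C=C(/CCC(=O)C(C)=C)CO[Si](c3ccccc3)(c3ccccc3)C(C)(C)C)c12 | intermediate
18 | 4-{[(2Z,6R)-3-{[(tert-butyldiphenylsilyl)oxy]methyl}-6-hydroxy-7-methylocta-2,7-dien-1-yl]oxy}-5-methyl-2H-chromen-2-one | Cc1cccc2oc(=O)cc(OC/C=C(/CC[C@@H](O)C(C)=C)CO[Si](c3ccccc3)(c3ccccc3)C(C)(C)C)c12 | intermediate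
19 | (2Z,6R)-3-{[(tert-butyldiphenylsilyl)oxy]methyl}-7-methyl-1-[(5-methyl-2-oxo-2H-chromen-4-yl)oxy]octa-2,7-dien-6-yl methanesulfonate | Cc1cccc2oc(=O)cc(OC/C=C(/CC[C@@H](OS(C)(=O)=O)C(C)=C)CO[Si](c3ccccc3)(c3ccccc3)C(C)(C)C)c12 | intermediate
20 | 4-{[(2Z,6S)-3-{[(tert-butyldiphenylsilyl)oxy]methyl}-6-hydroperoxy-7-methylocta-2,7-dien-1-yl]oxy}-5-methyl-2H-chromen-2-one | Cc1cccc2oc(=O)cc(OC/C=C(/CC[C@H](OO)C(C)=C)CO[Si](c3ccccc3)(c3ccccc3)C(C)(C)C)c12 | intermediate
21 | 4-{[(2Z,6S)-6-hydroperoxy-3-(hydroxymethyl)-7-methylocta-2,7-dien-1-yl]oxy}-5-methyl-2H-chromen-2-one | Cc1cccc2oc(=O)cc(OC/C=C(/CC[C@H](OO)C(C)=C)CO)c12 | target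

**Totals**
Total step count: 15. Longest linear sequence: 13 steps (steps 1–5 and 8–15); steps 6 and 7 form the short coumarin branch.

**Steps most likely to fail**

Step 14. The allylic mesylate may ionize and lose its configuration, hydroperoxide may attack the terminal methylene with allylic transposition, or hydroperoxide anion in aqueous base may attack the pyranone. The fallback replaces free hydrogen peroxide by a mono-protected peroxide nucleophile in a water-free dipolar medium. It sets out from mesylate 19. 2-Methoxyprop-2-yl hydroperoxide F1, made by ozonolysis of 2,3-dimethylbut-2-ene in methanol, is alkylated by 19 with CsOH·H2O in DMF at 0 °C. This known route to secondary hydroperoxides should give, with inversion, 4-{[(2Z,6S)-3-{[(tert-butyldiphenylsilyl)oxy]methyl}-6-[(2-methoxypropan-2-yl)peroxy]-7-methylocta-2,7-dien-1-yl]oxy}-5-methyl-2H-chromen-2-one F2, a peroxyketal that can be purified. Mild hydrolysis (AcOH/THF/H2O, rt) then releases the hydroperoxide, and the route is rejoined at 20.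

Step 2. The acetal-bearing Grignard reagent may fragment before carbometalation is complete, or the chelated alkenylmagnesium may add sluggishly to formaldehyde, which polymerizes, so that protonation on work-up leaves the 2-substituted allyl alcohol. The fallback keeps the carbomagnesiation but changes the one-carbon electrophile and its oxidation level. It sets out from 2 and 3 through the same oxamagnesacycle 5, which is trapped with dry CO2 (−20 °C → rt, then mild acid); the carboxylate lactonizes onto the cis C10 hydroxyl to give 4-[2-(1,3-dioxolan-2-yl)ethyl]furan-2(5H)-one F3. Reduction of this butenolide with i-Bu2AlH (CH2Cl2, −78 → 0 °C) opens it to the (Z)-diol, and the route is rejoined at 6.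

Step 3. Discrimination between the two primary allylic hydroxyls may be poor, giving mixtures of regioisomeric monoesters and diester. The fallback gives up reagent bulk for enzyme control and sets out from diol 6. Transesterification with vinyl acetate catalysed by immobilized lipase B from Candida antarctica (MTBE, rt), a known way to acylate the less hindered hydroxyl of 2-substituted butenediols, should give (Z)-3-[2-(1,3-dioxolan-2-yl)ethyl]-4-hydroxybut-2-en-1-yl acetate F4. Silylation (TBDPSCl, imidazole, DMF) then gives (Z)-4-[(tert-butyldiphenylsilyl)oxy]-3-[2-(1,3-dioxolan-2-yl)ethyl]but-2-en-1-yl acetate F5, and methanolysis (K2CO3, MeOH, 0 °C) removes the acetate, so that the route is rejoined at 9.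

**Further compounds**
F1 | step 14 | 2-methoxyprop-2-yl hydroperoxide | COC(C)(C)OO
F2 | step 14 | 4-{[(2Z,6S)-3-{[(tert-butyldiphenylsilyl)oxy]methyl}-6-[(2-methoxypropan-2-yl)peroxy]-7-methylocta-2,7-dien-1-yl]oxy}-5-methyl-2H-chromen-2-one | Cc1cccc2oc(=O)cc(OC/C=C(/CC[C@H](OOC(C)(C)OC)C(C)=C)CO[Si](c3ccccc3)(c3ccccc3)C(C)(C)C)c12
F3 | step 2 | 4-[2-(1,3-dioxolan-2-yl)ethyl]furan-2(5H)-one | O=C1OCC(CCC2OCCO2)=C1
F4 | step 3 | (Z)-3-[2-(1,3-dioxolan-2-yl)ethyl]-4-hydroxybut-2-en-1-yl acetate | CC(=O)OC/C=C(/CCC1OCCO1)CO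
F5 | step 3 | (Z)-4-[(tert-butyldiphenylsilyl)oxy]-3-[2-(1,3-dioxolan-2-yl)ethyl]but-2-en-1-yl acetate | CC(=O)OC/C=C(/CCC1OCCO1)CO[Si](c1ccccc1)(c1ccccc1)C(C)(C)C
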